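The flavone is cut across its pyranone (ring C). C4 is a carbonyl carbon whose only carbon neighbours are C4a of ring A and C3, so ring C can be stitched from three pieces: a ring-A o-iodophenol (C4a–I, C8a–OH), carbon monoxide as C4, and the ring-B arylacetylene as C3/C2. A single palladium-catalysed carbonylative alkynylation with ring closure in the same flask should make C4a–C4, C4–C3 and O1–C2. The iodophenol already bears the (R)-configured C8 side chain, drawn from (R)-limonene oxide and attached by Negishi coupling. Its C5 oxygen is silylated so that only the C8a hydroxyl can cyclise, and all protecting groups are silyl ethers that fluoride removes at the end.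

Key step: step 15

Remark 1: flavone numbering is used (O1, C2, C3, C4, C4a, C5–C8, C8a); ring A is the benzo ring, ring B the 2-aryl group, ring C the pyranone.
Remark 2: commercial (+)-limonene 1,2-oxide is the cis/trans mixture at the epoxide with (4R) configuration; both diastereomers should converge on the same keto aldehyde, so the mixture is used as such.
Remark 3: enaminone 25 is drawn as its E isomer; the geometry is lost on ring closure.
Remark 4: the tertiary alcohol is kept as its triethylsilyl ether up to the last step, so that zinc insertion, iodination and the carbonylation never see a free aliphatic hydroxyl and the final fluoride step unmasks everything at once.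

**Side chain (from limonene oxide)**

Step 1
Reactants: 1 (+)-limonene 1,2-oxide, (4R), cis/trans mixture
Product: 2 (3R)-6-oxo-3-(prop-1-en-2-yl)heptanal
Conditions: H5IO6 (1.2 equiv), THF/H2O, 0 °C → rt
Reagents that add atoms: water, O
Why: Acid-promoted epoxide hydrolysis followed by periodate glycol cleavage (Malaprade reaction) should open the ring between the two epoxide carbons of both diastereomers, leaving the isopropenyl group and the stereocentre (now β to the aldehyde, not enolisable) untouched.

Step 2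
Reactants: 2 (3R)-6-oxo-3-(prop-1-en-2-yl)heptanal
Product: 3 (3R)-6-oxo-3-(prop-1-en-2-yl)heptanoic acid
Conditions: NaClO2, NaH2PO4, 2-methyl-2-butene, t-BuOH/H2O, 0 °C → rt
Reagents that add atoms: sodium chlorite, [Na+].[O-]Cl=O
Why: Pinnick oxidation converts only the aldehyde into the acid under buffered conditions, and 2-methyl-2-butene scavenges hypochlorous acid so that the isopropenyl group is not chlorinated.

Step 3
Reactants: 3 (3R)-6-oxo-3-(prop-1-en-2-yl)heptanoic acid
Product: 4 (3R)-6-hydroxy-6-methyl-3-(prop-1-en-2-yl)heptanoic acid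
Conditions: MeMgBr (3.5 equiv), THF, −20 → 0 °C; aq. NH4Cl, then 1 M HCl to pH 4 at 0 °C
Reagents that add atoms: methylmagnesium bromide, C[Mg]Br
Why: The first equivalent forms the magnesium carboxylate, which resists further addition at 0 °C, so the excess reagent should add only to the methyl ketone (chemoselective Grignard addition) and give the gem-dimethyl carbinol.

Step 4
Reactants: 4 (3R)-6-hydroxy-6-methyl-3-(prop-1-en-2-yl)heptanoic acid
Product: 6 (5S)-5-(iodomethyl)-2,6-dimethylhept-6-en-2-ol, via Barton ester 5 (not isolated)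
Conditions: 1-hydroxypyridine-2(1H)-thione, DCC, DMAP (cat.), CH2Cl2, 0 °C → rt, dark; then CHI3 (2 equiv), PhH, hν (tungsten lamp), rt
Reagents that add atoms: iodoform, IC(I)I
Why: Barton decarboxylative iodination: the thiohydroxamate ester fragments under visible light to the primary radical at the former C2, which should abstract iodine from iodoform far faster than a homoallyl radical closes in a 3-exo sense, so the carboxyl carbon is excised without touching the stereocentre (the descriptor changes to S only through CIP priorities).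

Step 5
Reactants: 6 (5S)-5-(iodomethyl)-2,6-dimethylhept-6-en-2-ol
Product: 7 triethyl{[(5S)-5-(iodomethyl)-2,6-dimethylhept-6-en-2-yl]oxy}silane
Conditions: TESOTf, 2,6-lutidine, CH2Cl2, −78 → 0 °C
Reagents that add atoms: triethylsilyl triflate, CC[Si](CC)(CC)OS(=O)(=O)C(F)(F)F
Why: Silylation with a silyl triflate and a hindered pyridine base is the standard way to protect a tertiary alcohol, and the TES ether masks the hydroxyl during zinc insertion and iodination.

**Ring A**

Step 6
Reactants: 8 phloroglucinol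
Product: 9 5-(triisopropylsilyloxy)benzene-1,3-diol
Conditions: TIPSCl (1 equiv), imidazole, phloroglucinol (3 equiv), DMF, 0 °C → rt
Reagents that add atoms: triisopropylsilyl chloride, CC(C)[Si](Cl)(C(C)C)C(C)C
Why: With the C3-symmetric triol in excess, the bulky silyl chloride should give mainly the mono-ether (statistical mono-silylation), and unreacted phloroglucinol is washed out with water.

Step 7
Reactants: 9 5-(triisopropylsilyloxy)benzene-1,3-diol
Product: 10 [3,5-bis(methoxymethoxy)phenoxy]triisopropylsilane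
Conditions: MOMCl (2.5 equiv), i-Pr2NEt, CH2Cl2, 0 °C → rt
Reagents that add atoms: chloromethyl methyl ether, COCCl
Why: O-alkylation of both phenols (Williamson-type) gives the bis-acetal, which directs the next lithiation and keeps the two oxygens that will flank the coupling site small.

Step 8
Reactants: 10 [3,5-bis(methoxymethoxy)phenoxy]triisopropylsilane
Product: 12 [4-bromo-3,5-bis(methoxymethoxy)phenoxy]triisopropylsilane, via aryllithium 11 (not isolated)
Conditions: n-BuLi (1.1 equiv), THF, 0 °C; then BrCl2C–CCl2Br, −78 °C → rt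
Reagents that add atoms: 1,2-dibromotetrachloroethane, ClC(Cl)(Br)C(Cl)(Cl)Br
Why: Directed ortho-metalation: the two MOM ethers cooperatively steer butyllithium to the carbon between them (the future C8), and the aryllithium is then brominated by the electrophilic bromine donor.

**Union and ring-A precursor**

Step 9
Reactants: 7 triethyl{[(5S)-5-(iodomethyl)-2,6-dimethylhept-6-en-2-yl]oxy}silane; 12 [4-bromo-3,5-bis(methoxymethoxy)phenoxy]triisopropylsilane
Product: 14 {3,5-bis(methoxymethoxy)-4-[(2R)-5-methyl-2-(prop-1-en-2-yl)-5-(triethylsilyloxy)hexyl]phenoxy}triisopropylsilane, via alkylzinc iodide 13 (not isolated)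
Conditions: Zn dust (BrCH2CH2Br/TMSCl-activated), LiCl, THF, 25–40 °C; then 12, Pd(OAc)2 (2 mol%), SPhos (4 mol%), THF, rt → 50 °C
Reagents that add atoms: none
Why: LiCl-assisted zinc insertion into the primary iodide gives an alkylzinc whose stereocentre is β to the metal and therefore unaffected, and Negishi coupling with a dialkylbiarylphosphine–palladium catalyst, which favours reductive elimination over β-hydride elimination, should form the C(sp3)–C8 bond at the hindered aryl bromide.

Step 10
Reactants: 14 {3,5-bis(methoxymethoxy)-4-[(2R)-5-methyl-2-(prop-1-en-2-yl)-5-(triethylsilyloxy)hexyl]phenoxy}triisopropylsilane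
Product: 15 {2-iodo-3,5-bis(methoxymethoxy)-4-[(2R)-5-methyl-2-(prop-1-en-2-yl)-5-(triethylsilyloxy)hexyl]phenoxy}triisopropylsilane
Conditions: NIS (1.05 equiv), NaHCO3, MeCN, 0 °C → rt, dark
Reagents that add atoms: N-iodosuccinimide, O=C1CCC(=O)N1I
Why: Electrophilic aromatic iodination of the trioxygenated ring should be much faster than any reaction at the isopropenyl group (no free hydroxyl is present to trap an iodonium ion), and the two open ring positions are equivalent by symmetry, so only one mono-iodide can form.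

Step 11
Reactants: 15 {2-iodo-3,5-bis(methoxymethoxy)-4-[(2R)-5-methyl-2-(prop-1-en-2-yl)-5-(triethylsilyloxy)hexyl]phenoxy}triisopropylsilane
Product: 17 4-iodo-2-[(2R)-5-methyl-2-(prop-1-en-2-yl)-5-(triethylsilyloxy)hexyl]-5-(triisopropylsilyloxy)benzene-1,3-diol, via bis-TMS ether 16 (not isolated)
Conditions: TMSOTf (5 equiv), 2,2′-bipyridyl (7.5 equiv), CH2Cl2, 0 °C → rt; then H2O
Reagents that add atoms: none
Why: Silyl triflate/2,2′-bipyridyl cleavage of aryl MOM ethers passes through aryl trimethylsilyl ethers that hydrolyse on aqueous work-up; because the medium is non-protic and base-buffered, the isopropenyl group (prone to acid-induced chroman formation with the neighbouring phenols), the aryl iodide and the TIPS and TES ethers should survive.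

**Ring B**

Step 12
Reactants: 18 2,4-dihydroxybenzaldehyde
Product: 19 2,4-bis(triisopropylsilyloxy)benzaldehyde
Conditions: TIPSOTf (2.3 equiv), Et3N, CH2Cl2, 0 °C → rt
Reagents that add atoms: triisopropylsilyl triflate, CC(C)[Si](OS(=O)(=O)C(F)(F)F)(C(C)C)C(C)C
Why: The silyl triflate with amine base silylates both phenols, including the hydrogen-bonded ortho hydroxyl that reacts sluggishly with the silyl chloride.

Step 13
Reactants: 19 2,4-bis(triisopropylsilyloxy)benzaldehyde
Product: 20 [4-(2,2-dibromoethenyl)-1,3-phenylene]bis(oxy)bis(triisopropylsilane)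
Conditions: CBr4, PPh3, Zn dust, CH2Cl2, 0 °C → rt
Reagents that add atoms: carbon tetrabromide, BrC(Br)(Br)Br
Why: Ramirez dibromo-olefination (first stage of the Corey–Fuchs sequence) of the non-enolisable aldehyde; zinc dust consumes the bromophosphonium by-product, so the aryl silyl ethers stay intact.

Step 14
Reactants: 20 [4-(2,2-dibromoethenyl)-1,3-phenylene]bis(oxy)bis(triisopropylsilane)
Product: 22 1-ethynyl-2,4-bis(triisopropylsilyloxy)benzene, via lithium acetylide 21 (not isolated)
Conditions: n-BuLi (2.2 equiv), THF, −78 °C; then H2O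
Reagents that add atoms: none
Why: Second stage of the Corey–Fuchs sequence: bromine–lithium exchange, Fritsch–Buttenberg–Wiechell 1,2-shift and deprotonation give the acetylide, which is protonated on quench; no alkoxide is generated next to the ortho silyl ether, so silyl migration is avoided.

**Key step and end game**

Step 15
Reactants: 17 4-iodo-2-[(2R)-5-methyl-2-(prop-1-en-2-yl)-5-(triethylsilyloxy)hexyl]-5-(triisopropylsilyloxy)benzene-1,3-diol; 22 1-ethynyl-2,4-bis(triisopropylsilyloxy)benzene; 23 carbon monoxide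
Product: 26 2-[2,4-bis(triisopropylsilyloxy)phenyl]-7-hydroxy-8-[(2R)-5-methyl-2-(prop-1-en-2-yl)-5-(triethylsilyloxy)hexyl]-5-(triisopropylsilyloxy)-4H-chromen-4-one, via ynone 24 (not isolated), via enaminone 25 (not isolated)
Conditions: PdCl2(dppf) (5 mol%), CO (5 bar), Et2NH/THF (1:1), 60 °C, no copper salt
Reagents that add atoms: none
Why: Zerovalent palladium should insert into the C4a–I bond, CO insertion gives the aroyl-palladium, and copper-free acetylide transfer with reductive elimination gives ynone 24 (C4a–C4 and C4–C3); diethylamine then adds at C2 to give enaminone 25, and the C8a hydroxyl displaces the amine by addition–elimination (O1–C2). The closest known reaction type is the palladium-catalysed carbonylative Sonogashira coupling of o-iodophenols with terminal alkynes run in a secondary amine, which delivers flavones directly. Ring C is closed in a net 6-endo sense (6-endo-dig with respect to the ynone, realised as addition–elimination on the enaminone). No stereocentre is formed, and the remote (R) centre, the isopropenyl group and the silyl ethers should be inert to these neutral-to-basic conditions. Three selectivities are needed: carbonylative over direct alkynylation (secured by CO pressure, the absence of copper and a hindered, electron-rich aryl-palladium that takes up CO readily), 6-endo (flavone) over 5-exo (aurone) closure (secured by the amine-relayed enaminone pathway), and 8-alkyl over 6-alkyl regiochemistry (secured because the C5 oxygen carries TIPS, while the free C7 hydroxyl is para to C4a and cannot reach C2).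

Step 16
Reactants: 26 2-[2,4-bis(triisopropylsilyloxy)phenyl]-7-hydroxy-8-[(2R)-5-methyl-2-(prop-1-en-2-yl)-5-(triethylsilyloxy)hexyl]-5-(triisopropylsilyloxy)-4H-chromen-4-one
Product: 27 2-(2,4-dihydroxyphenyl)-5,7-dihydroxy-8-[(2R)-5-hydroxy-5-methyl-2-(prop-1-en-2-yl)hexyl]-4H-chromen-4-one (target)
Conditions: TBAF (6 equiv), AcOH (6 equiv), THF, 0 °C → rt
Reagents that add atoms: none
Why: Fluoride-driven desilylation (Si–F bond formation) should cleave the three aryl TIPS ethers and the tertiary TES ether in one operation, and the acetic acid buffer keeps the polyphenol from standing as a basic phenoxide; neither the isopropenyl group nor the tertiary alcohol reacts with fluoride.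

**Compound list**

1 | (+)-limonene 1,2-oxide, (4R)-1-methyl-4-(prop-1-en-2-yl)-7-oxabicyclo[4.1.0]heptane, cis/trans mixture | CC12OC1C[C@@H](CC2)C(C)=C | starting material
2 | (3R)-6-oxo-3-(prop-1-en-2-yl)heptanal | O=CC[C@@H](CCC(C)=O)C(C)=C | intermediate
3 | (3R)-6-oxo-3-(prop-1-en-2-yl)heptanoic acid | OC(=O)C[C@@H](CCC(C)=O)C(C)=C | intermediate
4 | (3R)-6-hydroxy-6-methyl-3-(prop-1-en-2-yl)heptanoic acid | OC(=O)C[C@@H](CCC(C)(C)O)C(C)=C | intermediate
5 | 2-thioxopyridin-1(2H)-yl (3R)-6-hydroxy-6-methyl-3-(prop-1-en-2-yl)heptanoate (Barton ester) | S=C1C=CC=CN1OC(=O)C[C@@H](CCC(C)(C)O)C(C)=C | intermediate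
6 | (5S)-5-(iodomethyl)-2,6-dimethylhept-6-en-2-ol | IC[C@@H](CCC(C)(C)O)C(C)=C | intermediate
7 | triethyl{[(5S)-5-(iodomethyl)-2,6-dimethylhept-6-en-2-yl]oxy}silane | IC[C@@H](CCC(C)(C)O[Si](CC)(CC)CC)C(C)=C | intermediate
8 | phloroglucinol | Oc1cc(O)cc(O)c1 | starting material
9 | 5-(triisopropylsilyloxy)benzene-1,3-diol | Oc1cc(O)cc(O[Si](C(C)C)(C(C)C)C(C)C)c1 | intermediate
10 | [3,5-bis(methoxymethoxy)phenoxy]triisopropylsilane | COCOc1cc(OCOC)cc(O[Si](C(C)C)(C(C)C)C(C)C)c1 | intermediate
11 | [2,6-bis(methoxymethoxy)-4-(triisopropylsilyloxy)phenyl]lithium | [Li]c1c(OCOC)cc(O[Si](C(C)C)(C(C)C)C(C)C)cc1OCOC | intermediate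
12 | [4-bromo-3,5-bis(methoxymethoxy)phenoxy]triisopropylsilane | Brc1c(OCOC)cc(O[Si](C(C)C)(C(C)C)C(C)C)cc1OCOC | intermediate
13 | {(2S)-5-methyl-2-(prop-1-en-2-yl)-5-(triethylsilyloxy)hexyl}zinc iodide | I[Zn]C[C@@H](CCC(C)(C)O[Si](CC)(CC)CC)C(C)=C | intermediate
14 | {3,5-bis(methoxymethoxy)-4-[(2R)-5-methyl-2-(prop-1-en-2-yl)-5-(triethylsilyloxy)hexyl]phenoxy}triisopropylsilane | C=C(C)[C@H](CCC(C)(C)O[Si](CC)(CC)CC)Cc1c(OCOC)cc(O[Si](C(C)C)(C(C)C)C(C)C)cc1OCOC | intermediate
15 | {2-iodo-3,5-bis(methoxymethoxy)-4-[(2R)-5-methyl-2-(prop-1-en-2-yl)-5-(triethylsilyloxy)hexyl]phenoxy}triisopropylsilane | C=C(C)[C@H](CCC(C)(C)O[Si](CC)(CC)CC)Cc1c(OCOC)cc(O[Si](C(C)C)(C(C)C)C(C)C)c(I)c1OCOC | intermediate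
16 | bis(trimethylsilyl) ether of 17: 4-iodo-2-[(2R)-alkyl]-1,3-bis(trimethylsilyloxy)-5-(triisopropylsilyloxy)benzene | C=C(C)[C@H](CCC(C)(C)O[Si](CC)(CC)CC)Cc1c(O[Si](C)(C)C)cc(O[Si](C(C)C)(C(C)C)C(C)C)c(I)c1O[Si](C)(C)C | intermediate
17 | 4-iodo-2-[(2R)-5-methyl-2-(prop-1-en-2-yl)-5-(triethylsilyloxy)hexyl]-5-(triisopropylsilyloxy)benzene-1,3-diol | C=C(C)[C@H](CCC(C)(C)O[Si](CC)(CC)CC)Cc1c(O)cc(O[Si](C(C)C)(C(C)C)C(C)C)c(I)c1O | intermediate
18 | 2,4-dihydroxybenzaldehyde | O=Cc1ccc(O)cc1O | starting material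
19 | 2,4-bis(triisopropylsilyloxy)benzaldehyde | O=Cc1ccc(O[Si](C(C)C)(C(C)C)C(C)C)cc1O[Si](C(C)C)(C(C)C)C(C)C | intermediate
20 | [4-(2,2-dibromoethenyl)-1,3-phenylene]bis(oxy)bis(triisopropylsilane) | BrC(Br)=Cc1ccc(O[Si](C(C)C)(C(C)C)C(C)C)cc1O[Si](C(C)C)(C(C)C)C(C)C | intermediate
21 | {[2,4-bis(triisopropylsilyloxy)phenyl]ethynyl}lithium | [Li]C#Cc1ccc(O[Si](C(C)C)(C(C)C)C(C)C)cc1O[Si](C(C)C)(C(C)C)C(C)C | intermediate
22 | 1-ethynyl-2,4-bis(triisopropylsilyloxy)benzene | C#Cc1ccc(O[Si](C(C)C)(C(C)C)C(C)C)cc1O[Si](C(C)C)(C(C)C)C(C)C | intermediate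
23 | carbon monoxide | [C-]#[O+] | starting material
24 | 1-{2,4-dihydroxy-3-[(2R)-5-methyl-2-(prop-1-en-2-yl)-5-(triethylsilyloxy)hexyl]-6-(triisopropylsilyloxy)phenyl}-3-[2,4-bis(triisopropylsilyloxy)phenyl]prop-2-yn-1-one | C=C(C)[C@H](CCC(C)(C)O[Si](CC)(CC)CC)Cc1c(O)cc(O[Si](C(C)C)(C(C)C)C(C)C)c(C(=O)C#Cc2ccc(O[Si](C(C)C)(C(C)C)C(C)C)cc2O[Si](C(C)C)(C(C)C)C(C)C)c1O | intermediate
25 | (E)-3-(diethylamino)-1-{2,4-dihydroxy-3-[(2R)-5-methyl-2-(prop-1-en-2-yl)-5-(triethylsilyloxy)hexyl]-6-(triisopropylsilyloxy)phenyl}-3-[2,4-bis(triisopropylsilyloxy)phenyl]prop-2-en-1-one | C=C(C)[C@H](CCC(C)(C)O[Si](CC)(CC)CC)Cc1c(O)cc(O[Si](C(C)C)(C(C)C)C(C)C)c(C(=O)/C=C(/N(CC)CC)c2ccc(O[Si](C(C)C)(C(C)C)C(C)C)cc2O[Si](C(C)C)(C(C)C)C(C)C)c1O | intermediate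
26 | 2-[2,4-bis(triisopropylsilyloxy)phenyl]-7-hydroxy-8-[(2R)-5-methyl-2-(prop-1-en-2-yl)-5-(triethylsilyloxy)hexyl]-5-(triisopropylsilyloxy)-4H-chromen-4-one | C=C(C)[C@H](CCC(C)(C)O[Si](CC)(CC)CC)Cc1c(O)cc(O[Si](C(C)C)(C(C)C)C(C)C)c2c(=O)cc(-c3ccc(O[Si](C(C)C)(C(C)C)C(C)C)cc3O[Si](C(C)C)(C(C)C)C(C)C)oc12 | intermediate
27 | 2-(2,4-dihydroxyphenyl)-5,7-dihydroxy-8-[(2R)-5-hydroxy-5-methyl-2-(prop-1-en-2-yl)hexyl]-4H-chromen-4-one | C=C(C)[C@H](CCC(C)(C)O)Cc1c(O)cc(O)c2c(=O)cc(-c3ccc(O)cc3O)oc12 | target

**Step count and risks**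

Total step count: 16. Longest linear sequence: 10 steps (steps 1, 2, 3, 4, 5, 9, 10, 11, 15, 16, from 1).

Steps most likely to fail:

1. Step 15 (key step). What may go wrong:
- direct, non-carbonylative alkynylation followed by closure to a benzofuran;
- 5-exo closure to the aurone;
- sluggish oxidative addition at the doubly ortho-substituted, phenoxide-rich iodide;
- loss of the C5 silyl group before ring closure, which would scramble the regiochemistry.

Fallback: build the ynone stepwise without carbon monoxide, setting out from iodide 15 and alkyne 22. Iodine–lithium exchange on 15 (n-BuLi, THF, −78 °C) should give the aryllithium F1, which is formylated with DMF to the benzaldehyde F2. Addition of lithium acetylide 21 (from 22 and n-BuLi) should give the propargylic alcohol F3 as a mixture of carbinol epimers. MnO2 oxidation should give the bis-MOM ynone F4. TMSOTf/2,2′-bipyridyl followed by water then frees the two phenols. The sequence rejoins the route at ynone 24, which is closed to 26 with Et2NH in THF through 25.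

2. Step 9 (Negishi coupling). What may go wrong:
- slow oxidative addition or transmetalation at the doubly ortho-alkoxylated bromide;
- β-hydride elimination from the alkylpalladium, giving a diene or eroding the allylic β-stereocentre through re-insertion;
- protodezincation.

Fallback: reverse the polarity, setting out from arene 10 (through aryllithium 11) and iodide 7. Transmetalation of 11 with MgBr2·OEt2 should give the arylmagnesium bromide F5, which is alkylated at the primary carbon of 7 under copper catalysis (Li2CuCl4, THF, −20 °C → rt, Kochi-type coupling). This returns to the route at 14.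

3. Step 4 (Barton iododecarboxylation). What may go wrong:
- derailment of the radical chain by addition of chain-carrying radicals to the isopropenyl group;
- 3-exo closure and 1,2-vinyl shift of the homoallyl radical;
- rearrangement of the thiohydroxamate ester to the pyridyl sulfide.

Fallback: an ionic one-carbon degradation setting out from acid 4. The trianion (LDA, 3.3 equiv, THF, −78 → 0 °C) is oxygenated (O2, then P(OEt)3) to the α-hydroxy acid F6 as a mixture of C2 epimers. Pb(OAc)4 (CH2Cl2, 0 °C) should cleave it with loss of CO2 to the nor-aldehyde F7, which is reduced at once with NaBH4 (MeOH, −20 °C) to the diol F8 before the α-centre can epimerise. I2/PPh3/imidazole then converts only the primary alcohol into the iodide, returning to the route at 6.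

**Further compounds**

F1 | step 15 | {3-[(2R)-5-methyl-2-(prop-1-en-2-yl)-5-(triethylsilyloxy)hexyl]-2,4-bis(methoxymethoxy)-6-(triisopropylsilyloxy)phenyl}lithium | C=C(C)[C@H](CCC(C)(C)O[Si](CC)(CC)CC)Cc1c(OCOC)cc(O[Si](C(C)C)(C(C)C)C(C)C)c([Li])c1OCOC
F2 | step 15 | 3-[(2R)-5-methyl-2-(prop-1-en-2-yl)-5-(triethylsilyloxy)hexyl]-2,4-bis(methoxymethoxy)-6-(triisopropylsilyloxy)benzaldehyde | C=C(C)[C@H](CCC(C)(C)O[Si](CC)(CC)CC)Cc1c(OCOC)cc(O[Si](C(C)C)(C(C)C)C(C)C)c(C=O)c1OCOC
F3 | step 15 | 1-{3-[(2R)-5-methyl-2-(prop-1-en-2-yl)-5-(triethylsilyloxy)hexyl]-2,4-bis(methoxymethoxy)-6-(triisopropylsilyloxy)phenyl}-3-[2,4-bis(triisopropylsilyloxy)phenyl]prop-2-yn-1-ol, both carbinol epimers | C=C(C)[C@H](CCC(C)(C)O[Si](CC)(CC)CC)Cc1c(OCOC)cc(O[Si](C(C)C)(C(C)C)C(C)C)c(C(O)C#Cc2ccc(O[Si](C(C)C)(C(C)C)C(C)C)cc2O[Si](C(C)C)(C(C)C)C(C)C)c1OCOC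
F4 | step 15 | 1-{3-[(2R)-5-methyl-2-(prop-1-en-2-yl)-5-(triethylsilyloxy)hexyl]-2,4-bis(methoxymethoxy)-6-(triisopropylsilyloxy)phenyl}-3-[2,4-bis(triisopropylsilyloxy)phenyl]prop-2-yn-1-one | C=C(C)[C@H](CCC(C)(C)O[Si](CC)(CC)CC)Cc1c(OCOC)cc(O[Si](C(C)C)(C(C)C)C(C)C)c(C(=O)C#Cc2ccc(O[Si](C(C)C)(C(C)C)C(C)C)cc2O[Si](C(C)C)(C(C)C)C(C)C)c1OCOC
F5 | step 9 | [2,6-bis(methoxymethoxy)-4-(triisopropylsilyloxy)phenyl]magnesium bromide | Br[Mg]c1c(OCOC)cc(O[Si](C(C)C)(C(C)C)C(C)C)cc1OCOC
F6 | step 4 | (3S)-2,6-dihydroxy-6-methyl-3-(prop-1-en-2-yl)heptanoic acid, both C2 epimers | OC(=O)C(O)[C@@H](CCC(C)(C)O)C(C)=C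
F7 | step 4 | (2S)-5-hydroxy-5-methyl-2-(prop-1-en-2-yl)hexanal | O=C[C@@H](CCC(C)(C)O)C(C)=C
F8 | step 4 | (2S)-5-methyl-2-(prop-1-en-2-yl)hexane-1,5-diol | OC[C@@H](CCC(C)(C)O)C(C)=C
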